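**Plan**

- The target is an erythro 8-O-4′ neolignan. C7 (the carbinol carbon on ring A) and C8 (the carbon carrying the ring-B aryl ether oxygen) are adjacent and anti, and C9 is a single CH2OH carbon that a vinyl group can stand in for. The retrosynthesis therefore cuts the C7–C8 bond, traces C9–OH back to a vinyl group, and traces the ArO–C8 unit back to an O-propargyl ether of the ring-B phenol.
- Forward, no ring is formed; both benzene rings come from commercial phenols. The ring-B phenol is elaborated (side-chain hydroboration, O-propargylation, silylation, alkyne hydroboration, double-bond transposition) into an E-γ-aryloxyallyl pinacolboronate.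
- This boronate is added to O-benzylsyringaldehyde, which joins C7 to C8. The vinyl group is then cut down to CH2OH and the silyl and benzyl groups are removed.
- Both stereocentres arise in the addition: the anti (7,8-erythro) relationship from the E geometry of the boronate in a chair transition state, the absolute configuration (7R,8S) from a chiral phosphoric acid.

Key step: step 7

Remark on the chemistry: the target is (7R,8S), i.e. anti in the zigzag Ar–C7–C8–C9 drawing, and 7R requires addition to the Si face of the formyl group. By analogy with the accepted model for phosphoric acid-catalysed allyl- and crotylboration of aryl aldehydes, the (S)-antipode of the 3,3′-bis(2,4,6-triisopropylphenyl)-BINOL phosphoric acid (TRIP) is assumed to deliver this face. The assignment would be checked on the first small batch of 13 (MTPA ester analysis), and the (R)-catalyst used if the sense proves opposite.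

**Route**

Step 1
Reactants: 1 4-allyl-2,6-dimethoxyphenol
Product: 3 4-(3-hydroxypropyl)-2,6-dimethoxyphenol, via bis(9-BBN) adduct 2 (not isolated)
Conditions: 9-BBN (2.3 equiv), THF, 0 °C to rt; then aq. NaOH, H2O2, 0 °C to rt
Reagents that add atoms: hydrogen peroxide, OO
Why: Hydroboration–oxidation: 9-BBN adds anti-Markovnikov to the terminal alkene (one further equivalent is consumed by the phenol as its borinate, released again in the basic peroxide work-up) and oxidative C–B cleavage gives the primary alcohol.

Step 2
Reactants: 3 4-(3-hydroxypropyl)-2,6-dimethoxyphenol; 4 propargyl bromide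
Product: 5 3-[3,5-dimethoxy-4-(prop-2-yn-1-yloxy)phenyl]propan-1-ol
Conditions: K2CO3, acetone, reflux
Reagents that add atoms: none
Why: Williamson ether synthesis: carbonate deprotonates only the phenol, so O-alkylation should occur at the phenolic oxygen and leave the primary alcohol alone.

Step 3
Reactants: 5 3-[3,5-dimethoxy-4-(prop-2-yn-1-yloxy)phenyl]propan-1-ol
Product: 6 tert-butyl{3-[3,5-dimethoxy-4-(prop-2-yn-1-yloxy)phenyl]propoxy}dimethylsilane
Conditions: TBSCl, imidazole, CH2Cl2, rt
Reagents that add atoms: tert-butyldimethylsilyl chloride, CC(C)(C)[Si](C)(C)Cl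
Why: Imidazole-promoted silylation of the primary alcohol removes the only protic group before the B–H and Ir–H steps.

Step 4
Reactants: 6 tert-butyl{3-[3,5-dimethoxy-4-(prop-2-yn-1-yloxy)phenyl]propoxy}dimethylsilane; 7 pinacolborane
Product: 8 2-[(1E)-3-{4-[3-(tert-butyldimethylsilyloxy)propyl]-2,6-dimethoxyphenoxy}prop-1-en-1-yl]-4,4,5,5-tetramethyl-1,3,2-dioxaborolane
Conditions: Cp2Zr(H)Cl (10 mol%), Et3N (10 mol%), neat, 60 °C
Reagents that add atoms: none
Why: Zirconocene hydride-catalysed hydroboration of a terminal alkyne: syn addition with boron at the terminal carbon gives the E-1-alkenylboronate, and propargyl ethers are standard substrates.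

Step 5
Reactants: 8 the E-1-alkenylboronate from step 4
Product: 9 2-[(2E)-3-{4-[3-(tert-butyldimethylsilyloxy)propyl]-2,6-dimethoxyphenoxy}prop-2-en-1-yl]-4,4,5,5-tetramethyl-1,3,2-dioxaborolane
Conditions: [Ir(cod)(PPh2Me)2]PF6 (3 mol%, activated with H2, then degassed), THF, rt; filtration through neutral alumina, used at once
Reagents that add atoms: none
Why: Cationic iridium hydride-catalysed 1,3-hydrogen shift (allyl ether to enol ether isomerisation), known for 3-silyloxy-1-propenylboronates and for allyl aryl ethers; conjugation of the alkene with oxygen drives the transposition and this catalyst type gives the E-enol ether under kinetic control.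

Step 6
Reactants: 10 syringaldehyde (4-hydroxy-3,5-dimethoxybenzaldehyde)
Product: 11 4-(benzyloxy)-3,5-dimethoxybenzaldehyde
Conditions: BnBr, K2CO3, DMF, 50 °C
Reagents that add atoms: benzyl bromide, BrCc1ccccc1
Why: Williamson benzylation of the phenol removes the acidic OH, which would otherwise protonate the boronate and deactivate the aldehyde as its phenoxide.

Step 7
Reactants: 9 the E-γ-aryloxyallyl pinacolboronate from step 5; 11 4-(benzyloxy)-3,5-dimethoxybenzaldehyde
Product: 13 (1R,2S)-1-[4-(benzyloxy)-3,5-dimethoxyphenyl]-2-{4-[3-(tert-butyldimethylsilyloxy)propyl]-2,6-dimethoxyphenoxy}but-3-en-1-ol, via O-pinacolboryl ether 12 (not isolated)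
Conditions: (S)-TRIP phosphoric acid (5 mol%), 4 Å MS, toluene, −30 °C; aq. NaHCO3 work-up
Reagents that add atoms: none
Why: The phosphoric acid hydrogen-bonds to a pinacol oxygen of 9, the aldehyde oxygen binds boron, and the bond between the formyl carbon and the aryloxy-bearing γ-carbon forms with allyl transposition through a six-membered chair (Zimmerman–Traxler type) transition state to give borate 12, which is hydrolysed on work-up. The closest known reaction type is the chiral phosphoric acid-catalysed allyl-, crotyl- and γ-alkoxyallylboration of aldehydes with pinacol boronates. No ring is formed. C8 is set relative to C7 by the E geometry of 9, because the aldehyde aryl group and the E-aryloxy group both sit equatorial in the chair and this gives the 7,8-anti (erythro) arrangement; C7 is set by the catalyst, whose 3,3′-aryl groups should leave only the Si face of the formyl group open, giving 7R and therefore 8S. The step needs anti diastereoselectivity, secured by the geometric purity and configurational stability of 9 at low temperature, and face selectivity, secured by the catalyst antipode and by running cold enough to suppress the uncatalysed background addition. The aldehyde cannot enolise, and the silyl ether, benzyl ether and enol ether should survive these anhydrous, nearly neutral conditions.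

Step 8
Reactants: 13 the homoallylic alcohol from step 7
Product: 15 (1R,2S)-1-[4-(benzyloxy)-3,5-dimethoxyphenyl]-2-{4-[3-(tert-butyldimethylsilyloxy)propyl]-2,6-dimethoxyphenoxy}propane-1,3-diol, via α-aryloxy aldehyde 14 (not isolated)
Conditions: O3, CH2Cl2/MeOH, −78 °C (Sudan Red 7B end point), N2 purge; then NaBH4, −78 to 0 °C
Reagents that add atoms: ozone, [O-][O+]=O
Why: Ozonolysis with reductive borohydride work-up: the terminal vinyl group should react well ahead of the benzenoid rings when the end point is set by the indicator dye, and reducing in the same flask means the epimerisable, retro-aldol-prone aldehyde 14 is never warmed or isolated, so C8 is retained.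

Step 9
Reactants: 15 the silyl-protected diol from step 8
Product: 16 (1R,2S)-1-[4-(benzyloxy)-3,5-dimethoxyphenyl]-2-[4-(3-hydroxypropyl)-2,6-dimethoxyphenoxy]propane-1,3-diol
Conditions: TBAF, THF, 0 °C to rt
Reagents that add atoms: none
Why: Fluoride-induced cleavage of the primary silyl ether; the benzyl ether, the aryl ethers and both stereocentres are inert to these non-acidic conditions.

Step 10
Reactants: 16 the benzyl-protected triol from step 9
Product: 17 (1R,2S)-1-(4-hydroxy-3,5-dimethoxyphenyl)-2-[4-(3-hydroxypropyl)-2,6-dimethoxyphenoxy]propane-1,3-diol (target)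
Conditions: H2 (1 atm), 10% Pd/C, EtOAc, rt
Reagents that add atoms: none
Why: Catalytic hydrogenolysis of the aryl benzyl ether, which under neutral conditions at one atmosphere should be much faster than C–O hydrogenolysis of the secondary benzylic alcohol, so stopping at consumption of 16 should leave C7–OH and its configuration intact.

**Compound list**

1 | 4-allyl-2,6-dimethoxyphenol | COc1cc(CC=C)cc(OC)c1O | starting material
2 | 9-{3-[4-(9-borabicyclo[3.3.1]nonan-9-yloxy)-3,5-dimethoxyphenyl]propyl}-9-borabicyclo[3.3.1]nonane | COc1cc(CCCB2C3CCCC2CCC3)cc(OC)c1OB1C2CCCC1CCC2 | intermediate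
3 | 4-(3-hydroxypropyl)-2,6-dimethoxyphenol | COc1cc(CCCO)cc(OC)c1O | intermediate
4 | propargyl bromide | C#CCBr | starting material
5 | 3-[3,5-dimethoxy-4-(prop-2-yn-1-yloxy)phenyl]propan-1-ol | COc1cc(CCCO)cc(OC)c1OCC#C | intermediate
6 | tert-butyl{3-[3,5-dimethoxy-4-(prop-2-yn-1-yloxy)phenyl]propoxy}dimethylsilane | COc1cc(CCCO[Si](C)(C)C(C)(C)C)cc(OC)c1OCC#C | intermediate
7 | pinacolborane | CC1(C)OBOC1(C)C | starting material
8 | 2-[(1E)-3-{4-[3-(tert-butyldimethylsilyloxy)propyl]-2,6-dimethoxyphenoxy}prop-1-en-1-yl]-4,4,5,5-tetramethyl-1,3,2-dioxaborolane | COc1cc(CCCO[Si](C)(C)C(C)(C)C)cc(OC)c1OC/C=C/B1OC(C)(C)C(C)(C)O1 | intermediate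
9 | 2-[(2E)-3-{4-[3-(tert-butyldimethylsilyloxy)propyl]-2,6-dimethoxyphenoxy}prop-2-en-1-yl]-4,4,5,5-tetramethyl-1,3,2-dioxaborolane | COc1cc(CCCO[Si](C)(C)C(C)(C)C)cc(OC)c1O/C=C/CB1OC(C)(C)C(C)(C)O1 | intermediate
10 | syringaldehyde | COc1cc(C=O)cc(OC)c1O | starting material
11 | 4-(benzyloxy)-3,5-dimethoxybenzaldehyde | COc1cc(C=O)cc(OC)c1OCc1ccccc1 | intermediate
12 | 2-{[(1R,2S)-1-[4-(benzyloxy)-3,5-dimethoxyphenyl]-2-{4-[3-(tert-butyldimethylsilyloxy)propyl]-2,6-dimethoxyphenoxy}but-3-en-1-yl]oxy}-4,4,5,5-tetramethyl-1,3,2-dioxaborolane | COc1cc([C@@H](OB2OC(C)(C)C(C)(C)O2)[C@H](C=C)Oc2c(OC)cc(CCCO[Si](C)(C)C(C)(C)C)cc2OC)cc(OC)c1OCc1ccccc1 | intermediate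
13 | (1R,2S)-1-[4-(benzyloxy)-3,5-dimethoxyphenyl]-2-{4-[3-(tert-butyldimethylsilyloxy)propyl]-2,6-dimethoxyphenoxy}but-3-en-1-ol | COc1cc([C@@H](O)[C@H](C=C)Oc2c(OC)cc(CCCO[Si](C)(C)C(C)(C)C)cc2OC)cc(OC)c1OCc1ccccc1 | intermediate
14 | (2R,3R)-3-[4-(benzyloxy)-3,5-dimethoxyphenyl]-2-{4-[3-(tert-butyldimethylsilyloxy)propyl]-2,6-dimethoxyphenoxy}-3-hydroxypropanal | COc1cc([C@@H](O)[C@H](C=O)Oc2c(OC)cc(CCCO[Si](C)(C)C(C)(C)C)cc2OC)cc(OC)c1OCc1ccccc1 | intermediate
15 | (1R,2S)-1-[4-(benzyloxy)-3,5-dimethoxyphenyl]-2-{4-[3-(tert-butyldimethylsilyloxy)propyl]-2,6-dimethoxyphenoxy}propane-1,3-diol | COc1cc([C@@H](O)[C@H](CO)Oc2c(OC)cc(CCCO[Si](C)(C)C(C)(C)C)cc2OC)cc(OC)c1OCc1ccccc1 | intermediate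
16 | (1R,2S)-1-[4-(benzyloxy)-3,5-dimethoxyphenyl]-2-[4-(3-hydroxypropyl)-2,6-dimethoxyphenoxy]propane-1,3-diol | COc1cc([C@@H](O)[C@H](CO)Oc2c(OC)cc(CCCO)cc2OC)cc(OC)c1OCc1ccccc1 | intermediate
17 | (1R,2S)-1-(4-hydroxy-3,5-dimethoxyphenyl)-2-[4-(3-hydroxypropyl)-2,6-dimethoxyphenoxy]propane-1,3-diol | COc1cc([C@@H](O)[C@H](CO)Oc2c(OC)cc(CCCO)cc2OC)cc(OC)c1O | target

**Step count and risks**

Total: 10 steps. Longest linear sequence: 9 steps (steps 1–5 and 7–10, from 4-allyl-2,6-dimethoxyphenol).

Steps most likely to fail:

Step 7. The risk is incomplete discrimination between the two faces of the electron-rich aldehyde, for instance through an uncatalysed background addition; the anti relationship should be unaffected. The fallback is classical resolution in place of catalyst control. It sets out from 13 of inadequate enantiomeric purity (in the limit the racemic anti alcohol from the thermal addition of 9 to 11 in toluene at room temperature). The alcohol would be esterified with (S)-2-methoxy-2-phenylacetic acid (DCC, DMAP, CH2Cl2) to give the (S)-O-methylmandelate ester of the (1R,2S)-alcohol F1 and the (S)-O-methylmandelate ester of the (1S,2R)-alcohol F2. These would be separated by chromatography or crystallisation, and F1 cleaved with K2CO3 in methanol. The fallback comes back to the route at 13.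

Step 5. The risk is incomplete or geometrically unselective double-bond transposition, or loss of the enol ether allylboronate by hydrolysis or protodeboronation during isolation. The fallback gives up the isolated reagent. It sets out from 8 and 11, which would be combined with a cationic iridium(I) phosphine catalyst and the chiral phosphoric acid in one flask, so that transposition and addition run in tandem and the E-allylboronate is consumed by the aldehyde as it forms. This is the known relay of alkenylboronate transposition with acid-catalysed allylboration. It passes through 9 and 12 without isolation, makes no compound outside the list (F0), and comes back to the route at 13.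

Step 8. The risk is over-oxidation of the two trialkoxybenzene rings or the benzyl ether by ozone, or epimerisation at C8 if the aldehyde survives too long. The fallback replaces ozone by a stepwise osmium-based cleavage. It sets out from 13, which would be dihydroxylated (cat. OsO4, NMO, acetone/water) to 1-[4-(benzyloxy)-3,5-dimethoxyphenyl]-2-{4-[3-(tert-butyldimethylsilyloxy)propyl]-2,6-dimethoxyphenoxy}butane-1,3,4-triol F3 (C1 and C2 as in 13, mixture of C3 epimers). The terminal 1,2-diol would be cleaved with NaIO4 in buffered aqueous THF at 0 °C to aldehyde 14, which is reduced at once with NaBH4. The fallback comes back to the route at 15.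

**Further compounds**

F1 | step 7 | (1R,2S)-1-[4-(benzyloxy)-3,5-dimethoxyphenyl]-2-{4-[3-(tert-butyldimethylsilyloxy)propyl]-2,6-dimethoxyphenoxy}but-3-en-1-yl (S)-2-methoxy-2-phenylacetate | COc1cc([C@@H](OC(=O)[C@@H](OC)c2ccccc2)[C@H](C=C)Oc2c(OC)cc(CCCO[Si](C)(C)C(C)(C)C)cc2OC)cc(OC)c1OCc1ccccc1
F2 | step 7 | (1S,2R)-1-[4-(benzyloxy)-3,5-dimethoxyphenyl]-2-{4-[3-(tert-butyldimethylsilyloxy)propyl]-2,6-dimethoxyphenoxy}but-3-en-1-yl (S)-2-methoxy-2-phenylacetate | COc1cc([C@H](OC(=O)[C@@H](OC)c2ccccc2)[C@@H](C=C)Oc2c(OC)cc(CCCO[Si](C)(C)C(C)(C)C)cc2OC)cc(OC)c1OCc1ccccc1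
F0 | step 5 | none | none
F3 | step 8 | 1-[4-(benzyloxy)-3,5-dimethoxyphenyl]-2-{4-[3-(tert-butyldimethylsilyloxy)propyl]-2,6-dimethoxyphenoxy}butane-1,3,4-triol (C1 and C2 as in 13, C3 epimers) | COc1cc([C@@H](O)[C@H](C(O)CO)Oc2c(OC)cc(CCCO[Si](C)(C)C(C)(C)C)cc2OC)cc(OC)c1OCc1ccccc1
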